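The plan cuts the two side-chain bonds of the five-membered ring, C1–C10 and C5–C6 (guaiane numbering). That ring carries H1 and H5 trans on neighbouring carbons, directly beside the oxidised carbon C4. This is the imprint of a nucleophile and an electrophile added one after the other to a cyclopentenone. In one flask, an enantioselective copper-catalysed addition of isopropenylmagnesium bromide to cyclopent-2-enone fixes C1. The enolate is then alkylated at C5 by an allylic bromide, anti to the new group. Three small achiral pieces thus give a trans-2,3-disubstituted cyclopentanone holding every skeletal carbon except the C4 methyl group. A carbonyl-ene closure of the seven-membered ring follows.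

Key step: step 5

Remark on numbering: guaiane numbering is used throughout. C1 and C5 are the ring fusion, C4 the former carbonyl carbon, C7 bears isopropyl, C8 the ester, C10 the carbinol, C14 is the C10 methyl and C15 the C4 methyl. α is the face of H1. Bicyclic compounds that still lack C15 are named as 15-norguaianes, and "TBS-vanilloyl" means 4-(tert-butyldimethylsilyloxy)-3-methoxybenzoyl.

Assumption: the ligand enantiomer that gives (R) at C1 with this Grignard reagent is settled on the simple adduct. Both enantiomers are sold, and one of them is written in step 5.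

Step 1
Reactants: 1 methyl 3-methylbut-2-enoate
Product: 3 methyl 2-(hydroxymethyl)-3-methylbut-3-enoate (racemic), via lithium dienolate 2 (not isolated)
Conditions: LiN(iPr)2, THF, −78 °C; CH2O (gas, cracked from paraformaldehyde), −78 to −20 °C; H2O
Reagents that add atoms: formaldehyde, C=O
Why: Aldol-type hydroxymethylation, in which the lithium dienolate of a senecioate reacts kinetically at its α carbon and the alkene moves out of conjugation; the new α centre is racemic and is erased in step 2.

Step 2
Reactants: 3 methyl 2-(hydroxymethyl)-3-methylbut-3-enoate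
Product: 4 methyl 2-(hydroxymethyl)-3-methylbut-2-enoate
Conditions: DBU (0.3 equiv), toluene, 60 °C
Reagents that add atoms: none
Why: Base-catalysed prototropic isomerisation, in which DBU removes the doubly activated α proton and reprotonation at the γ carbon gives the more stable tetrasubstituted conjugated ester, while the amidine is too weak to form the alkoxide that would start a retro-aldol loss of formaldehyde.

Step 3
Reactants: 4 methyl 2-(hydroxymethyl)-3-methylbut-2-enoate
Product: 5 methyl 2-(bromomethyl)-3-methylbut-2-enoate
Conditions: CBr4, PPh3, CH2Cl2, 0 °C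
Reagents that add atoms: carbon tetrabromide, BrC(Br)(Br)Br
Why: Appel reaction, a neutral SN2 displacement of the oxyphosphonium group at the primary allylic carbon, so the alkene stays in place and the ester meets no acid.

Step 4
Reactants: 6 2-bromopropene
Product: 7 isopropenylmagnesium bromide
Conditions: Mg turnings, Et2O, reflux
Reagents that add atoms: magnesium, [Mg]
Why: Ordinary Grignard formation from a vinylic bromide, carried out in Et2O because THF lowers the selectivity of copper-catalysed conjugate additions.

Step 5
Reactants: 8 cyclopent-2-enone; 7 isopropenylmagnesium bromide; 5 methyl 2-(bromomethyl)-3-methylbut-2-enoate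
Product: 10 methyl 3-methyl-2-{[(1S,5R)-2-oxo-5-(prop-1-en-2-yl)cyclopentyl]methyl}but-2-enoate (trans; H1 α; H5 β), via bromomagnesium enolate 9 (not isolated)
Conditions: CuBr·SMe2 (5 mol %), (R)-1-[(S)-2-(diphenylphosphino)ferrocenyl]ethyldicyclohexylphosphine (6 mol %), tBuOMe, −75 °C, slow addition of 7 (1.1 equiv); then DMPU, 5 (1.5 equiv), −75 to −20 °C
Reagents that add atoms: none
Why: The copper–diphosphine complex, in which copper is monovalent, takes the isopropenyl group from magnesium, binds the enone at its C=C bond and passes the group to the β carbon, which forms C1–C10 and leaves the bromomagnesium enolate 9 with its double bond only between C4 and C5. Once DMPU has loosened the magnesium aggregate, 9 displaces bromide at the CH2Br carbon of 5 in an SN2 reaction and forms C5–C6; the closest known chemistry is the copper-catalysed enantioselective conjugate addition of Grignard reagents to cyclic enones with trapping of the enolate, the three-component coupling of prostaglandin synthesis. No ring is closed. C1 is set by the ligand, which decides the face of the enone that is attacked, and C5 by the substrate, because 5 approaches anti to the new isopropenyl group and any cis isomer can still be equilibrated to trans through the enol. The step needs 1,4- rather than 1,2-addition (secured by the catalyst, the low temperature and slow addition of 7), single alkylation at C5 before proton exchange shifts the enolate to C3 (secured by the excess of a very reactive, ester-activated allylic bromide) and SN2 rather than SN2' attack (secured by the two methyl groups that shield the alkene terminus C11).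

Step 6
Reactants: 10 keto ester
Product: 11 (2S,3R)-2-[2-(hydroxymethyl)-3-methylbut-2-enyl]-3-(prop-1-en-2-yl)cyclopentan-1-ol (both C4 epimers)
Conditions: LiAlH4, Et2O, 0 °C to rt
Reagents that add atoms: none
Why: Hydride reduction takes the conjugated ester by 1,2-attack to the allylic alcohol, carries any lactone formed on the way through to the diol and also reduces the ketone, whose new C4 carbinol centre may be a mixture because step 7 removes it.

Step 7
Reactants: 11 diol
Product: 12 3-methyl-2-{[(1S,5R)-2-oxo-5-(prop-1-en-2-yl)cyclopentyl]methyl}but-2-enal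
Conditions: (COCl)2, DMSO, CH2Cl2, −78 °C; Et3N, −78 to 0 °C
Reagents that add atoms: none
Why: Swern oxidation, in which both hydroxyl groups become alkoxysulfonium ions at −78 °C and collapse together when Et3N is added, so no hydroxy aldehyde remains to close to a lactol and over-oxidise, neither alkene moves, and C5, again α to a ketone, keeps its favoured trans arrangement.

Step 8
Reactants: 12 keto enal
Product: 13 8β-hydroxy-15-nor-1αH,5βH-guaia-7(11),10(14)-dien-4-one
Conditions: Me2AlCl (2.5 equiv), CH2Cl2 (0.01 M), −78 to −20 °C
Reagents that add atoms: none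
Why: Type 2 intramolecular carbonyl-ene reaction, known to give 3-methylenecycloheptanols with alkylaluminium halides, in which C9 attacks the aluminium-bound aldehyde while a C14 hydrogen passes to oxygen; the chair-like seven-membered transition state with both fusion bonds equatorial places C8 on the β face of the isopropenyl plane and obliges the oxygen to stand axial and β to reach that hydrogen (8β-OH), H1 on the α face being out of reach, and the ketone stays out because it is the poorer enophile and would need a strained five-membered closure.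

Step 9
Reactants: 14 vanillic acid
Product: 16 4-(tert-butyldimethylsilyloxy)-3-methoxybenzoic acid, via bis-silylated vanillic acid 15 (not isolated)
Conditions: TBSCl (2.2 equiv), imidazole, DMF, rt; then AcOH/THF/H2O, rt
Reagents that add atoms: tert-butyldimethylsilyl chloride, CC(C)(C)[Si](C)(C)Cl
Why: Silylation of both acidic groups followed by selective hydrolysis of the far more labile silyl ester leaves only the phenol masked.

Step 10
Reactants: 13 hydroxy dienone; 16 protected vanillic acid
Product: 17 8β-(TBS-vanilloyloxy)-15-nor-1αH,5βH-guaia-7(11),10(14)-dien-4-one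
Conditions: DCC, DMAP, CH2Cl2, rt
Reagents that add atoms: none
Why: Steglich esterification, in which the acylpyridinium ion acylates the hindered secondary alcohol at oxygen without breaking the C8–O bond, so the 8β configuration is kept.

Step 11
Reactants: 17 dienone ester
Product: 19 8β-(TBS-vanilloyloxy)-10α-hydroxy-15-nor-1αH,5βH-guai-7(11)-en-4-one, via tertiary hydroperoxide 18 (not isolated)
Conditions: Mn(dpm)3 (10 mol %, dpm = dipivaloylmethanate), PhSiH3, O2 (1 atm), iPrOH/CH2Cl2, 0 °C; then PPh3
Reagents that add atoms: dioxygen, O=O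
Why: Mukaiyama hydration, in which hydrogen atom transfer from the metal hydride selects the open 1,1-disubstituted alkene over the tetrasubstituted one and gives the tertiary C10 radical, which O2 meets on the α face because A1,3 strain with the isopropylidene methyl holds the 8β-aroyloxy group axial, syn-axial to C10 and next to H5 on the β face.

Step 12
Reactants: 19 hydroxy enone ester
Product: 20 8β-(TBS-vanilloyloxy)-10α-hydroxy-15-nor-1αH,5βH,7αH-guaian-4-one (7β-isopropyl)
Conditions: [Ir(cod)(PCy3)(py)]PF6 (10 mol %), H2 (50 bar), CH2Cl2, rt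
Reagents that add atoms: none
Why: Homogeneous hydrogenation with a cationic iridium catalyst, one of the few that reduce tetrasubstituted alkenes, should deliver hydrogen to the α face of C7=C11 because the axial 8β-ester oxygen stands perpendicular to the alkene plane on the β face and the 10β-methyl group lies on that face too, which makes H7 α and the isopropyl group β, cis to the ester.

Step 13
Reactants: 20 hydroxy ketone
Product: 21 8β-(TBS-vanilloyloxy)-10α-(trimethylsilyloxy)-15-nor-1αH,5βH,7αH-guaian-4-one
Conditions: N-(trimethylsilyl)imidazole, CH2Cl2, rt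
Reagents that add atoms: N-(trimethylsilyl)imidazole, C[Si](C)(C)n1ccnc1
Why: Silylation with a neutral, powerful silyl donor masks the tertiary alcohol, so that no alkoxide competes for the triflating agent in step 14, and it does not enolise the ketone.

Step 14
Reactants: 21 silyl ether ketone
Product: 23 8β-(TBS-vanilloyloxy)-10α-(trimethylsilyloxy)-15-nor-1αH,5βH,7αH-guai-3-en-4-yl trifluoromethanesulfonate, via potassium enolate 22 (not isolated)
Conditions: KN(SiMe3)2, THF, −78 °C; PhNTf2, −78 to 0 °C
Reagents that add atoms: N-phenylbis(trifluoromethanesulfonimide), O=S(=O)(N(c1ccccc1)S(=O)(=O)C(F)(F)F)C(F)(F)F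
Why: Kinetic enolate formation and O-triflation, in which the bulky amide takes a proton from the open C3 methylene and not the tertiary, flanked C5–H, so the double bond is fixed at C3=C4, C5 is untouched, and the aryl ester has no α hydrogen to lose.

Step 15
Reactants: 23 enol triflate
Product: 24 8β-(TBS-vanilloyloxy)-10α-(trimethylsilyloxy)-1αH,5βH,7αH-guai-3-ene
Conditions: MeZnCl, Pd(PPh3)4 (5 mol %), THF, rt to 50 °C
Reagents that add atoms: methylzinc chloride, C[Zn]Cl
Why: Negishi cross-coupling of an enol triflate, in which zerovalent palladium inserts into the C4–O bond, zinc hands over methyl and reductive elimination installs C15 with the alkene in place, while the organozinc reagent leaves the ester and the silyl ethers alone.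

Step 16
Reactants: 24 guai-3-ene
Product: 25 3α,4α-epoxy-8β-(TBS-vanilloyloxy)-10α-(trimethylsilyloxy)-1αH,5βH,7αH-guaiane
Conditions: mCPBA, CH2Cl2, 0 °C
Reagents that add atoms: 3-chloroperoxybenzoic acid, O=C(OO)c1cccc(Cl)c1
Why: Prilezhaev epoxidation of the only alkene, for which the trans fusion locks the cyclopentene as an envelope with C1 bent to the α side, so attack on the α face is staggered with respect to the allylic bonds at C2 and C5 whereas attack on the β face would eclipse the pseudo-axial H2β and H5 and meets the 10β-methyl group, which sets C3 and C4 together as the α epoxide.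

Step 17
Reactants: 25 protected epoxide
Product: 26 3α,4α-epoxy-10α-hydroxy-1αH,5βH,7αH-guaian-8β-yl 4-hydroxy-3-methoxybenzoate (CNP0136245.2)
Conditions: Bu4NF, AcOH (1:1), THF, 0 °C
Reagents that add atoms: none
Why: Fluoride-induced cleavage of both Si–O bonds, buffered with acetic acid so that neither the epoxide nor the ester meets a strongly basic oxide, and no stereocentre is affected.

Compound list
1 | methyl 3-methylbut-2-enoate | COC(=O)C=C(C)C | starting material
2 | lithium 1-methoxy-3-methylbuta-1,3-dien-1-olate | C=C(C)C=C(OC)O[Li] | intermediate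
3 | methyl 2-(hydroxymethyl)-3-methylbut-3-enoate (racemic) | C=C(C)C(CO)C(=O)OC | intermediate
4 | methyl 2-(hydroxymethyl)-3-methylbut-2-enoate | COC(=O)C(CO)=C(C)C | intermediate
5 | methyl 2-(bromomethyl)-3-methylbut-2-enoate | COC(=O)C(CBr)=C(C)C | intermediate
6 | 2-bromopropene | CC(Br)=C | starting material
7 | isopropenylmagnesium bromide | C=C(C)[Mg]Br | intermediate
8 | cyclopent-2-enone | O=C1C=CCC1 | starting material
9 | bromomagnesium (R)-3-(prop-1-en-2-yl)cyclopent-1-en-1-olate | C=C(C)[C@@H]1CCC(O[Mg]Br)=C1 | intermediate
10 | methyl 3-methyl-2-{[(1S,5R)-2-oxo-5-(prop-1-en-2-yl)cyclopentyl]methyl}but-2-enoate | C=C(C)[C@@H]1CCC(=O)[C@H]1CC(=C(C)C)C(=O)OC | intermediate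
11 | (2S,3R)-2-[2-(hydroxymethyl)-3-methylbut-2-enyl]-3-(prop-1-en-2-yl)cyclopentan-1-ol, carbinol centre open | C=C(C)[C@@H]1CCC(O)[C@H]1CC(=C(C)C)CO | intermediate
12 | 3-methyl-2-{[(1S,5R)-2-oxo-5-(prop-1-en-2-yl)cyclopentyl]methyl}but-2-enal | C=C(C)[C@@H]1CCC(=O)[C@H]1CC(=C(C)C)C=O | intermediate
13 | 8β-hydroxy-15-nor-1αH,5βH-guaia-7(11),10(14)-dien-4-one | O[C@@H]1CC(=C)[C@@H]2CCC(=O)[C@H]2CC1=C(C)C | intermediate
14 | vanillic acid | COc1cc(C(=O)O)ccc1O | starting material
15 | tert-butyldimethylsilyl 4-(tert-butyldimethylsilyloxy)-3-methoxybenzoate | COc1cc(C(=O)O[Si](C)(C)C(C)(C)C)ccc1O[Si](C)(C)C(C)(C)C | intermediate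
16 | 4-(tert-butyldimethylsilyloxy)-3-methoxybenzoic acid | COc1cc(C(=O)O)ccc1O[Si](C)(C)C(C)(C)C | intermediate
17 | 8β-(TBS-vanilloyloxy)-15-nor-1αH,5βH-guaia-7(11),10(14)-dien-4-one | COc1cc(C(=O)O[C@@H]2CC(=C)[C@@H]3CCC(=O)[C@H]3CC2=C(C)C)ccc1O[Si](C)(C)C(C)(C)C | intermediate
18 | 10α-hydroperoxide of 17 (10β-methyl) | COc1cc(C(=O)O[C@@H]2C[C@@](C)(OO)[C@@H]3CCC(=O)[C@H]3CC2=C(C)C)ccc1O[Si](C)(C)C(C)(C)C | intermediate
19 | 8β-(TBS-vanilloyloxy)-10α-hydroxy-15-nor-1αH,5βH-guai-7(11)-en-4-one | COc1cc(C(=O)O[C@@H]2C[C@@](C)(O)[C@@H]3CCC(=O)[C@H]3CC2=C(C)C)ccc1O[Si](C)(C)C(C)(C)C | intermediate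
20 | 8β-(TBS-vanilloyloxy)-10α-hydroxy-15-nor-1αH,5βH,7αH-guaian-4-one | COc1cc(C(=O)O[C@@H]2C[C@@](C)(O)[C@@H]3CCC(=O)[C@H]3C[C@@H]2C(C)C)ccc1O[Si](C)(C)C(C)(C)C | intermediate
21 | 10-O-trimethylsilyl ether of 20 | COc1cc(C(=O)O[C@@H]2C[C@@](C)(O[Si](C)(C)C)[C@@H]3CCC(=O)[C@H]3C[C@@H]2C(C)C)ccc1O[Si](C)(C)C(C)(C)C | intermediate
22 | potassium C3=C4 enolate of 21 | COc1cc(C(=O)O[C@@H]2C[C@@](C)(O[Si](C)(C)C)[C@@H]3CC=C(O[K])[C@H]3C[C@@H]2C(C)C)ccc1O[Si](C)(C)C(C)(C)C | intermediate
23 | C3=C4 enol triflate of 21 | COc1cc(C(=O)O[C@@H]2C[C@@](C)(O[Si](C)(C)C)[C@@H]3CC=C(OS(=O)(=O)C(F)(F)F)[C@H]3C[C@@H]2C(C)C)ccc1O[Si](C)(C)C(C)(C)C | intermediate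
24 | 8β-(TBS-vanilloyloxy)-10α-(trimethylsilyloxy)-1αH,5βH,7αH-guai-3-ene | COc1cc(C(=O)O[C@@H]2C[C@@](C)(O[Si](C)(C)C)[C@@H]3CC=C(C)[C@H]3C[C@@H]2C(C)C)ccc1O[Si](C)(C)C(C)(C)C | intermediate
25 | 3α,4α-epoxide of 24 | COc1cc(C(=O)O[C@@H]2C[C@@](C)(O[Si](C)(C)C)[C@@H]3C[C@H]4O[C@@]4(C)[C@H]3C[C@@H]2C(C)C)ccc1O[Si](C)(C)C(C)(C)C | intermediate
26 | 3α,4α-epoxy-10α-hydroxy-1αH,5βH,7αH-guaian-8β-yl 4-hydroxy-3-methoxybenzoate | COc1cc(C(=O)O[C@@H]2C[C@@](C)(O)[C@@H]3C[C@H]4O[C@@]4(C)[C@H]3C[C@@H]2C(C)C)ccc1O | target

Total step count: 17. Longest linear sequence: 15 steps (1, 2, 3, 5, 6, 7, 8, 10, 11, 12, 13, 14, 15, 16, 17).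

Steps most likely to fail

**Step 5.** Face selection by the catalyst may be weak with a branched alkenyl Grignard reagent. Alkylation of the magnesium enolate may also be slow, which lets proton exchange with the product move the enolate to C3 and opens the way to multiple alkylation.

The fallback runs from 8 and 7 back to 10 and separates the addition from the alkylation. Enolate 9 is silylated in the flask with Me3SiCl to give (R)-trimethyl{[3-(prop-1-en-2-yl)cyclopent-1-en-1-yl]oxy}silane F1. This is isolated, so its enantiomeric purity can be checked and the ligand changed without spending 5. MeLi in THF at 0 °C then releases lithium (R)-3-(prop-1-en-2-yl)cyclopent-1-en-1-olate F2, with the double bond still between C4 and C5. This more nucleophilic, magnesium-free enolate is alkylated by 5 in THF/DMPU at −78 °C to give 10.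

**Step 8.** The hindered, conjugated aldehyde may react too slowly. Methyl transfer from aluminium, ionisation of the allylic aluminium alkoxide or binding of the Lewis acid to the ketone could then take over, and the chair-like transition state may not be followed cleanly.

The fallback runs from 12 back to 13 and makes C8–C9 by an organometallic addition instead of a pericyclic reaction. Selenium-catalysed ene-type chlorination (NCS, PhSeCl 10 mol %, CH2Cl2, rt) of the electron-rich isopropenyl group gives 2-{[(1S,5R)-5-(3-chloroprop-1-en-2-yl)-2-oxocyclopentyl]methyl}-3-methylbut-2-enal F3. CrCl2 in THF/DMF at high dilution converts it into the allylchromium dichloride F4. This species adds to aldehydes but not to ketones (Nozaki–Hiyama allylation). It does so through a closed six-membered transition state of the same shape as the ene one, and gives 13 after work-up.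

**Step 12.** The catalyst may not turn over at the crowded tetrasubstituted alkene, or hydrogen may be delivered to the β face through binding of the metal to the ester carbonyl.

The fallback runs from 13 back to 20. The alkene is reduced as an activated enone, and C8 is then set again from C10:
- 13 is hydrated as in step 11, through the 10α-hydroperoxide F5, to 8β,10α-dihydroxy-15-nor-1αH,5βH-guai-7(11)-en-4-one F6.
- MnO2 in CH2Cl2 oxidises only the allylic alcohol, giving 10α-hydroxy-15-nor-1αH,5βH-guai-7(11)-ene-4,8-dione F7.
- H2 over Pd/C in EtOAc should reduce this pulegone-type enone from the α face, away from the axial 10β-methyl group, to 10α-hydroxy-15-nor-1αH,5βH,7αH-guaiane-4,8-dione F8.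
- Me4NBH(OAc)3 in MeCN/AcOH at −20 °C binds to the 10α-hydroxyl and delivers hydride to the α face of C8 only (Evans–Saksena reduction). The C4 ketone has no neighbouring hydroxyl and stays. The product is 8β,10α-dihydroxy-15-nor-1αH,5βH,7αH-guaian-4-one F9.
- Steglich esterification of the secondary alcohol of F9 with 16 gives 20.

Further compounds
F1 | step 5 | (R)-trimethyl{[3-(prop-1-en-2-yl)cyclopent-1-en-1-yl]oxy}silane | C=C(C)[C@@H]1CCC(O[Si](C)(C)C)=C1
F2 | step 5 | lithium (R)-3-(prop-1-en-2-yl)cyclopent-1-en-1-olate | C=C(C)[C@@H]1CCC(O[Li])=C1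
F3 | step 8 | 2-{[(1S,5R)-5-(3-chloroprop-1-en-2-yl)-2-oxocyclopentyl]methyl}-3-methylbut-2-enal | C=C(CCl)[C@@H]1CCC(=O)[C@H]1CC(=C(C)C)C=O
F4 | step 8 | allylchromium dichloride derived from F3 | C=C(C[Cr](Cl)Cl)[C@@H]1CCC(=O)[C@H]1CC(=C(C)C)C=O
F5 | step 12 | 10α-hydroperoxy-8β-hydroxy-15-nor-1αH,5βH-guai-7(11)-en-4-one | O[C@@H]1C[C@@](C)(OO)[C@@H]2CCC(=O)[C@H]2CC1=C(C)C
F6 | step 12 | 8β,10α-dihydroxy-15-nor-1αH,5βH-guai-7(11)-en-4-one | O[C@@H]1C[C@@](C)(O)[C@@H]2CCC(=O)[C@H]2CC1=C(C)C
F7 | step 12 | 10α-hydroxy-15-nor-1αH,5βH-guai-7(11)-ene-4,8-dione | O=C1C[C@@](C)(O)[C@@H]2CCC(=O)[C@H]2CC1=C(C)C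
F8 | step 12 | 10α-hydroxy-15-nor-1αH,5βH,7αH-guaiane-4,8-dione | O=C1C[C@@](C)(O)[C@@H]2CCC(=O)[C@H]2C[C@@H]1C(C)C
F9 | step 12 | 8β,10α-dihydroxy-15-nor-1αH,5βH,7αH-guaian-4-one | O[C@@H]1C[C@@](C)(O)[C@@H]2CCC(=O)[C@H]2C[C@@H]1C(C)C
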